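**Retrosynthetic overview**
1. Numbering: C1 = enol acetate CH, C3 = quaternary carbinol carbon, C20 = CHO carbon, C6=C7 = chain alkene, C10 = ring CH.
2. End game: both acetates go on last, onto an (R)-2-alkyl-2-silyloxysuccinaldehyde in which only the C1 aldehyde can enolise.
3. C2–C3: catalytic enantioselective acetate aldol on an α-keto ester (sets C3), followed by double partial reduction.
4. C4–C5: allylic alkylation of oxalacetate with monocyclofarnesyl acetate, then loss of the extra CO2Et.
5. The only ring is made first, by proton-initiated enantioselective head-to-tail cyclisation of acyclic all-E farnesyl acetate, halted after one ring (sets C10).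

Assumption: the recoverable chiral ligand of step 1 is bought or made by one O-alkylation of (R)-BINOL, and it is not counted as a step.

**Step 1**
Reactants: 1 (2E,6E)-farnesyl acetate
Product: 2 (2E)-3-methyl-5-[(1S)-2,6,6-trimethylcyclohex-2-en-1-yl]pent-2-en-1-yl acetate
Conditions: (R)-2'-[(2-fluorobenzyl)oxy]-1,1'-binaphthalen-2-ol (2.2 equiv), SnCl4 (2.0 equiv), toluene, −78 °C, 48 h; pyridine, then aq NaHCO3
Reagents that add atoms: none
Why: Proposed new method: the tin-bound binaphthol is a chiral Brønsted acid that protonates only the electron-rich terminal C10=C11 alkene on one face while C6=C7 closes on it through a chair (anti addition), which sets the ring CH as S in the sense this promoter family shows for the normal ring A series; the C2=C3 alkene is switched off by its allylic acetoxy group, whose C=O also binds tin, so the tertiary cation loses a ring CH2 proton to the ligand oxygen and gives the endocyclic alkene instead of a second ring, and any exocyclic isomer re-enters the same cation without touching the stereocentre; the closest known reaction type is polyene cyclisation induced by a Lewis acid-assisted chiral Brønsted acid, which is stepwise and is known to leave partly cyclised ring A products.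

**Step 2**
Reactants: 2 (2E)-3-methyl-5-[(1S)-2,6,6-trimethylcyclohex-2-en-1-yl]pent-2-en-1-yl acetate; 3 diethyl oxalacetate sodium salt
Product: 5 ethyl (5E)-6-methyl-2-oxo-8-[(1S)-2,6,6-trimethylcyclohex-2-en-1-yl]oct-5-enoate, via allylated oxalacetate diester 4 (not isolated)
Conditions: Pd(PPh3)4 (5 mol %), DMSO, 40 °C; then LiCl, H2O, 110 °C
Reagents that add atoms: none
Why: In this Tsuji–Trost allylic alkylation the soft, bulky enolate attacks the unsubstituted terminus of the η3-allylpalladium with the E geometry kept, and the Krapcho de-ethoxycarbonylation that follows removes only the ester β to the ketone, so the two epimers of 4 converge and no new stereocentre remains.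

**Step 3**
Reactants: 6 S-tert-butyl thioacetate
Product: 7 1-(tert-butylsulfanyl)-1-(trimethylsilyloxy)ethene
Conditions: LiN(i-Pr)2 (commercial solution), THF, −78 °C; Me3SiCl, −78 °C to rt
Reagents that add atoms: chlorotrimethylsilane C[Si](C)(C)Cl
Why: Kinetic enolisation of the thioester followed by O-silylation gives the silyl ketene thioacetal, and no stereocentre is formed.

**Step 4**
Reactants: 5 ethyl (5E)-6-methyl-2-oxo-8-[(1S)-2,6,6-trimethylcyclohex-2-en-1-yl]oct-5-enoate; 7 1-(tert-butylsulfanyl)-1-(trimethylsilyloxy)ethene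
Product: 8 ethyl (2R,5E)-2-[2-(tert-butylsulfanyl)-2-oxoethyl]-6-methyl-2-(trimethylsilyloxy)-8-[(1S)-2,6,6-trimethylcyclohex-2-en-1-yl]oct-5-enoate
Conditions: Cu(OTf)2 (10 mol %), 2,2'-(propane-2,2-diyl)bis[(4R)-4-tert-butyl-4,5-dihydrooxazole] (11 mol %), THF, −78 °C; non-acidic work-up (filtration through silica)
Reagents that add atoms: none
Why: In this catalytic enantioselective Mukaiyama aldol (Evans type) the α-keto ester chelates the square-planar copper bis(oxazoline), the tert-butyl groups of the (R,R) ligand leave only the re face of the ketone open, C3 is therefore set as R by catalyst control alone, and silyl transfer delivers the tertiary silyl ether while the alkenes stay inert.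

**Step 5**
Reactants: 8 ethyl (2R,5E)-2-[2-(tert-butylsulfanyl)-2-oxoethyl]-6-methyl-2-(trimethylsilyloxy)-8-[(1S)-2,6,6-trimethylcyclohex-2-en-1-yl]oct-5-enoate
Product: 9 (2R)-2-{(3E)-4-methyl-6-[(1S)-2,6,6-trimethylcyclohex-2-en-1-yl]hex-3-en-1-yl}-2-(trimethylsilyloxy)butanedial
Conditions: i-Bu2AlH (2.3 equiv), CH2Cl2, −78 °C; MeOH, then aq potassium sodium tartrate
Reagents that add atoms: none
Why: In this low-temperature partial reduction of an ester and a thioester, both tetrahedral aluminium adducts persist at −78 °C (the ester adduct is held by the α-silyloxy group) and collapse to aldehydes only on work-up, leaving C3 untouched.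

**Step 6**
Reactants: 9 (2R)-2-{(3E)-4-methyl-6-[(1S)-2,6,6-trimethylcyclohex-2-en-1-yl]hex-3-en-1-yl}-2-(trimethylsilyloxy)butanedial
Product: 12 (1E,3R,6E)-3-acetoxy-3-formyl-7-methyl-9-[(1S)-2,6,6-trimethylcyclohex-2-en-1-yl]nona-1,6-dien-1-yl acetate, via silyl ether enol acetate 10 (not isolated), via hydroxy enol acetate 11 (not isolated)
Conditions: Ac2O, Et3N, DMAP, CH2Cl2, 0 °C to rt; then Et3N·3HF, rt, same flask
Reagents that add atoms: acetic anhydride CC(=O)OC(C)=O
Why: DMAP-catalysed enol acetylation can act only on the C1 aldehyde because the other CHO sits on a quaternary carbon, the poor silyloxide leaving group holds back E1cB loss, and the bulky C3 forces the E enol acetate; fluoride desilylation and DMAP acetylation of the tertiary alcohol follow only once C2 carries no acidic hydrogen, so C3 stays R.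

**Compound list**
1 | (2E,6E)-farnesyl acetate | CC(=O)OC/C=C(\C)CC/C=C(\C)CCC=C(C)C | starting material
2 | (2E)-3-methyl-5-[(1S)-2,6,6-trimethylcyclohex-2-en-1-yl]pent-2-en-1-yl acetate | CC(=O)OC/C=C(\C)CC[C@@H]1C(C)=CCCC1(C)C | intermediate
3 | diethyl oxalacetate sodium salt | [Na+].CCOC(=O)C([O-])=CC(=O)OCC | starting material
4 | diethyl 2-{(2E)-3-methyl-5-[(1S)-2,6,6-trimethylcyclohex-2-en-1-yl]pent-2-en-1-yl}-3-oxobutanedioate (both epimers at the malonyl-type CH) | CCOC(=O)C(=O)C(C/C=C(\C)CC[C@@H]1C(C)=CCCC1(C)C)C(=O)OCC | intermediate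
5 | ethyl (5E)-6-methyl-2-oxo-8-[(1S)-2,6,6-trimethylcyclohex-2-en-1-yl]oct-5-enoate | CCOC(=O)C(=O)CC/C=C(\C)CC[C@@H]1C(C)=CCCC1(C)C | intermediate
6 | S-tert-butyl thioacetate | CC(=O)SC(C)(C)C | starting material
7 | 1-(tert-butylsulfanyl)-1-(trimethylsilyloxy)ethene | C=C(O[Si](C)(C)C)SC(C)(C)C | intermediate
8 | ethyl (2R,5E)-2-[2-(tert-butylsulfanyl)-2-oxoethyl]-6-methyl-2-(trimethylsilyloxy)-8-[(1S)-2,6,6-trimethylcyclohex-2-en-1-yl]oct-5-enoate | CC(C)(C)SC(=O)C[C@@](C(=O)OCC)(CC/C=C(\C)CC[C@@H]1C(C)=CCCC1(C)C)O[Si](C)(C)C | intermediate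
9 | (2R)-2-{(3E)-4-methyl-6-[(1S)-2,6,6-trimethylcyclohex-2-en-1-yl]hex-3-en-1-yl}-2-(trimethylsilyloxy)butanedial | O=CC[C@@](C=O)(CC/C=C(\C)CC[C@@H]1C(C)=CCCC1(C)C)O[Si](C)(C)C | intermediate
10 | (1E,3R,6E)-3-formyl-7-methyl-3-(trimethylsilyloxy)-9-[(1S)-2,6,6-trimethylcyclohex-2-en-1-yl]nona-1,6-dien-1-yl acetate | CC(=O)O/C=C/[C@@](C=O)(CC/C=C(\C)CC[C@@H]1C(C)=CCCC1(C)C)O[Si](C)(C)C | intermediate
11 | (1E,3R,6E)-3-formyl-3-hydroxy-7-methyl-9-[(1S)-2,6,6-trimethylcyclohex-2-en-1-yl]nona-1,6-dien-1-yl acetate | CC(=O)O/C=C/[C@@](C=O)(CC/C=C(\C)CC[C@@H]1C(C)=CCCC1(C)C)O | intermediate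
12 | (1E,3R,6E)-3-acetoxy-3-formyl-7-methyl-9-[(1S)-2,6,6-trimethylcyclohex-2-en-1-yl]nona-1,6-dien-1-yl acetate (CNP0244145.1) | CC(=O)O/C=C/[C@@](C=O)(CC/C=C(\C)CC[C@@H]1C(C)=CCCC1(C)C)OC(C)=O | target

**Step count**
Total step count: 6.
Longest linear sequence: 5 (steps 1, 2, 4, 5, 6).

**Steps most likely to fail**

Step 1. The risks are over-cyclisation to a drimane, ionisation of the allylic acetate, a mixture of endocyclic and exocyclic alkenes, and an ee below about 90 %, which would need chiral HPLC of 2. The fallback sets out from 1 and comes back at 2. It replaces the proton by an iodonium initiator. N-iodosuccinimide, activated by a stoichiometric chiral binaphthol-derived phosphoramidite (toluene, −40 °C), attacks the terminal alkene. The same chair closure then gives (2E)-5-[(1R,5S)-5-iodo-2,6,6-trimethylcyclohex-2-en-1-yl]-3-methylpent-2-en-1-yl acetate F1. Its C–I bond is cleaved with Bu3SnH and Et3B in toluene at 0 °C to give 2.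

Step 2. The risks are attack at the tertiary allyl terminus, double allylation, and loss of CO or self-condensation of the keto ester on heating. The fallback sets out from 2 and comes back at 5. It avoids the decarboxylation altogether. Ethyl pyruvate is silylated (Me3SiCl, Et3N, DMF) to ethyl 2-(trimethylsilyloxy)prop-2-enoate F2. This is added slowly to 2, Pd2(dba)3, dppe and Bu4N[Ph3SiF2] in THF. The pyruvate enolate is thus released only at the rate at which the allylpalladium consumes it. Aldolate formation is reversible and C-allylation is not, so 5 forms directly.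

Step 6. The risks are β-elimination to the enedial and an E/Z mixture. The fallback sets out from 5 and comes back at 11. It builds the E enol acetate from an alkyne rather than from an enolate.
- Enantioselective addition of trimethylsilylacetylene to 5 (Zn(OTf)2, Et3N, and the enantiomer of a chiral N,N-dimethylamino alcohol ligand that gives R) affords ethyl (2R,5E)-2-hydroxy-6-methyl-2-[(trimethylsilyl)ethynyl]-8-[(1S)-2,6,6-trimethylcyclohex-2-en-1-yl]oct-5-enoate F3.
- Bu4NF gives ethyl (2R,5E)-2-ethynyl-2-hydroxy-6-methyl-8-[(1S)-2,6,6-trimethylcyclohex-2-en-1-yl]oct-5-enoate F4.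
- Pinacolborane with Cp2ZrHCl (10 mol %) hydroborates only the alkyne, giving ethyl (2R,5E)-2-hydroxy-6-methyl-2-[(E)-2-(4,4,5,5-tetramethyl-1,3,2-dioxaborolan-2-yl)ethenyl]-8-[(1S)-2,6,6-trimethylcyclohex-2-en-1-yl]oct-5-enoate F5.
- i-Bu2AlH at −78 °C gives (2R,5E)-2-hydroxy-6-methyl-2-[(E)-2-(4,4,5,5-tetramethyl-1,3,2-dioxaborolan-2-yl)ethenyl]-8-[(1S)-2,6,6-trimethylcyclohex-2-en-1-yl]oct-5-enal F6.
- Cu(OAc)2 with Et3N in MeCN under air replaces boron by acetate with retention of the E geometry (Chan–Lam type coupling) and gives 11.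
- 11 is acetylated as in the last operation of step 6.

**Further compounds**
F1 | step 1 | (2E)-5-[(1R,5S)-5-iodo-2,6,6-trimethylcyclohex-2-en-1-yl]-3-methylpent-2-en-1-yl acetate | CC(=O)OC/C=C(\C)CC[C@@H]1C(C)=CC[C@@H](C1(C)C)I
F2 | step 2 | ethyl 2-(trimethylsilyloxy)prop-2-enoate | C=C(O[Si](C)(C)C)C(=O)OCC
F3 | step 6 | ethyl (2R,5E)-2-hydroxy-6-methyl-2-[(trimethylsilyl)ethynyl]-8-[(1S)-2,6,6-trimethylcyclohex-2-en-1-yl]oct-5-enoate | C[Si](C)(C)C#C[C@@](C(=O)OCC)(CC/C=C(\C)CC[C@@H]1C(C)=CCCC1(C)C)O
F4 | step 6 | ethyl (2R,5E)-2-ethynyl-2-hydroxy-6-methyl-8-[(1S)-2,6,6-trimethylcyclohex-2-en-1-yl]oct-5-enoate | C#C[C@@](C(=O)OCC)(CC/C=C(\C)CC[C@@H]1C(C)=CCCC1(C)C)O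
F5 | step 6 | ethyl (2R,5E)-2-hydroxy-6-methyl-2-[(E)-2-(4,4,5,5-tetramethyl-1,3,2-dioxaborolan-2-yl)ethenyl]-8-[(1S)-2,6,6-trimethylcyclohex-2-en-1-yl]oct-5-enoate | CC1(C)OB(/C=C/[C@@](C(=O)OCC)(CC/C=C(\C)CC[C@@H]2C(C)=CCCC2(C)C)O)OC1(C)C
F6 | step 6 | (2R,5E)-2-hydroxy-6-methyl-2-[(E)-2-(4,4,5,5-tetramethyl-1,3,2-dioxaborolan-2-yl)ethenyl]-8-[(1S)-2,6,6-trimethylcyclohex-2-en-1-yl]oct-5-enal | CC1(C)OB(/C=C/[C@@](C=O)(CC/C=C(\C)CC[C@@H]2C(C)=CCCC2(C)C)O)OC1(C)C
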